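(The numbers in the tables are simulated for substances that don't exist.)

**Counted partner.** Coupling partner obeys a simple ledger: what was charged is either still free or has been spent on something. I held Monday's flask, the one asked about, to that ledger, counting amounts as fractions of the starting material charged.

all flasks: starting material 0.50 M
- Monday's: coupling partner 0.65 M; protic impurity 0.050 M; temperature 40 °C; the very flask that is asked about, followed so far
- Tuesday's: coupling partner 0.65 M; protic impurity 0.050 M; temperature 35 °C; run made earlier
- flask: coupling partner 0.650 M; protic impurity 0.0500 M; temperature 40 °C; time 10 h

| run | time / h | target / % | starting material / % |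
|---|---|---|---|
| Monday's | 1.00 | 33.5 | 31.8 |
| Monday's | 3.00 | 38.7 | 22.0 |
| Monday's | 5.00 | 41.4 | 19.3 |
| Monday's | 8.00 | 43.5 | 17.9 |
| Tuesday's | 1.00 | 29.6 | 36.3 |
| Tuesday's | 3.00 | 37.8 | 23.2 |
| Tuesday's | 5.00 | 39.1 | 21.9 |
| Tuesday's | 8.00 | 42.7 | 19.4 |

(standard deviation of a reading: 1 percentage point)

- amber: at 10 h add starting material, 50.0% of the amount charged, then wait 5.0 h
- grey: change nothing and wait 5.0 h more
- red: at 10 h raise the temperature by 10 K, then wait 5.0 h
- blue: at 10 h add coupling partner, 50.0% of the amount charged, then wait 5.0 h

- what is added takes up no volume worth counting
- a reading or a percentage of target counts all its forms, free or not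

* target, in percent of the starting material first charged, at 10 h
* which option adds most target ("none" when 2 percentage points or less is all one gets) (amber / grey / red / blue / none)
* target present, in percent of the starting material first charged, after amber
* target present, in percent of the starting material first charged, after blue

**Main step.** If one partner turned one starting material into target, the charge of 1.30 partner stood above the need. Yet Monday's flask held 43.5% target at 8.00 h.

**Adding impurity.** If the protic impurity took one partner each, it cost 0.100. That left 1.20 usable partner, still above one, so the stall stayed unexplained.

**Adding side channel.** Target and starting material summed to 61.4%, so a side channel held the rest. Tuesday's flask, at 35 °C, read 19.4% starting material at 8.00 h, against 17.9% in Monday's flask at 40 °C, and I read that pattern as the mark of a limiting reagent. I took partner as that reagent. Usable partner over starting material consumed came to 1.46, and this is the partner price, the partner spent per starting material consumed. Target per starting material consumed was 0.530.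

**Going round.** In Monday's flask the hourly gain of target over the last interval was 0.519 of the gain before it. Applying that factor once gave 44.2% at 10 h. Applying it again gave a creep of 0.94 percentage points over the next 5.0 h, less than the 2 points that counts.

**The options.** The price takes the usable partner as used, so I gave grey, amber and red the creep, which put amber at 45.2%. Blue adds 0.650 partner, which buys 0.445 of starting material, more than the 17.9% standing at the last reading. At the share above, that remainder gives 9.5 points, so 53.7%.

**The forecast.** The forecast gave 44.6% at 10 h, blue as best, 48% after amber, higher than mine, and 54% after blue, on the ground: “Blue restores partner”.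

**The result.** Monday's flask gives 44.2% at 10 h. The best option is blue, which adds 9.8 points and ends at 54.0%, while amber ends at 44.8%.

    starting material + coupling partner → target (k = 3.90 L mol⁻¹ h⁻¹, Ea = 53.0 kJ mol⁻¹)
    starting material + 2 coupling partner → side product (k = 16.0 L² mol⁻² h⁻¹, Ea = 51.0 kJ mol⁻¹)
    coupling partner + protic impurity → quenched reagent (k = 59.0 L mol⁻¹ h⁻¹, Ea = 71.0 kJ mol⁻¹)
    coupling partner + target ⇌ idle adduct, settled at all times (K = 1.30 L mol⁻¹, ΔH = −40.0 kJ mol⁻¹)
    (constants at 40 °C)

**Further flask.** Counting one partner per target, two per side product and one more per idle adduct, Monday's flask at 10.0 h stands at 1.46 partner per starting material consumed, with 0.34% of its partner left. A neighbour flask, the same but with 1.2 M starting material, has 0.500 usable partner. At my price that buys 0.342, leaving 65.8% starting material and giving 18.1% target. That neighbour flask holds 66% starting material and 18.3% target at 10.0 h, with 0% of its partner left.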